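**Assumption:** (R)-3-methylcyclohexanone is the chiral starting material, and both trisubstituted alkenes are E, as in the target (the target's (4R,5R) configuration was derived from its SMILES).

**Retrosynthesis**
1. The last C–C bond, butenolide C3–CH2, is made by Ni/photoredox decarboxylative coupling of a primary acid-derived radical with 3-bromofuran-2(5H)-one.
2. The C6=C7 E-trisubstituted alkene comes from cross-metathesis of a 1,1-disubstituted alkene on the cyclohexenone with an ester-bearing terminal alkene; that alkene is made by Johnson–Claisen.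
3. The enone comes from a Babler–Dauben 1,3-transposition of a tertiary allylic alcohol. The quaternary centre comes from sequential α′-alkylation (chain first, then Me) of (R)-5-methylcyclohexenone, with the C5-Me controlling the face.
4. No ring is built: the cyclohexenone is the pool ring and the butenolide is the purchased 3-bromofuranone.

**Step 1**
Reactants: 1 (R)-3-methylcyclohexanone
Product: 2 silyl enol ether
Conditions: LDA, THF, −78 °C; then TMSCl, Et3N, −78 °C → rt
Reagents that add atoms: chlorotrimethylsilane, C[Si](C)(C)Cl
Why: kinetic enolization at the less hindered C6-H2 (about 4:1 over C2) followed by O-silylation; the stereocentre is untouched, and the minor regioisomer is removed after step 2.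

**Step 2**
Reactants: 2
Product: 3 (R)-5-methylcyclohex-2-en-1-one
Conditions: Pd(OAc)2 (1 equiv; or 10 mol% with O2), MeCN, rt
Reagents that add atoms: none
Why: Saegusa–Ito oxidation gives the regiodefined enone, which makes the CH2 next to the C5-Me stereocentre the only α′-site for the later alkylations; the minor isomer (achiral 3-methylcyclohexenone) is removed by chromatography.

**Step 3**
Reactants: 3; 4 4-bromo-2-methylbut-1-ene
Product: 5 (5R,6S)-5-methyl-6-(3-methylbut-3-en-1-yl)cyclohex-2-en-1-one
Conditions: LDA, THF, −78 °C; then 4, HMPA, −78 → −20 °C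
Reagents that add atoms: none beyond reactant 4
Why: kinetic α′-deprotonation gives the cross-conjugated enolate, and SN2 alkylation at C6 puts the chain trans to the 5-Me; C6 is epimerizable and is reset in step 4.

**Step 4**
Reactants: 5
Product: 6 (5R,6R)-5,6-dimethyl-6-(3-methylbut-3-en-1-yl)cyclohex-2-en-1-one
Conditions: LDA, THF, −78 °C; then MeI, HMPA, −78 → 0 °C
Reagents that add atoms: iodomethane, CI
Why: enolate alkylation in which A(1,2)-strain holds the C5-Me pseudoaxial, so MeI attacks anti to it. The new methyl ends up trans to the 5-Me and the pre-installed chain cis, which sets the quaternary centre to match the target by substrate control from the pool stereocentre.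

**Step 5**
Reactants: 6
Product: 7 (5R,6R)-1,5,6-trimethyl-6-(3-methylbut-3-en-1-yl)cyclohex-2-en-1-ol (C1 epimeric mixture)
Conditions: MeLi, CeCl3, THF, −78 °C
Reagents that add atoms: methyllithium, C[Li]
Why: Imamoto organocerium 1,2-addition; there is no enolizable α-H (C6 is quaternary), so the addition is clean, and the new C1 stereocentre is destroyed in step 6.

**Step 6**
Reactants: 7
Product: 8 (4R,5R)-3,4,5-trimethyl-4-(3-methylbut-3-en-1-yl)cyclohex-2-en-1-one
Conditions: PCC, NaOAc, 4 Å MS, CH2Cl2, rt
Reagents that add atoms: none
Why: Babler–Dauben oxidative 1,3-transposition moves the carbonyl to the former β-carbon and leaves a β-methyl enone next to the quaternary centre; the stereocentres are not involved.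

**Step 7**
Reactants: 9 hex-5-en-2-one
Product: 10 3-methylhepta-1,6-dien-3-ol
Conditions: CH2=CHMgBr, THF, 0 °C
Reagents that add atoms: vinylmagnesium bromide, C=C[Mg]Br
Why: Grignard addition to the methyl ketone gives the linalool-type tertiary allylic alcohol; its racemic carbinol stereocentre is erased in step 8.

**Step 8**
Reactants: 10
Product: 11 ethyl (4E)-5-methylnona-4,8-dienoate
Conditions: CH3C(OEt)3 (10 equiv), EtCO2H (cat.), 140 °C, EtOH removed
Reagents that add atoms: triethyl orthoacetate, CC(OCC)(OCC)OCC
Why: Johnson–Claisen [3,3] rearrangement through a chair transition state with the larger CH2R group equatorial gives the E-trisubstituted alkene (about 85:15) and the CH2CO2Et homologation.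

**Step 9**
Reactants: 8; 11 (3 equiv)
Product: 12 ethyl (4E,8E)-5,9-dimethyl-11-[(1R,2R)-1,2,6-trimethyl-4-oxocyclohex-5-en-1-yl]undeca-4,8-dienoate
Conditions: Hoveyda–Grubbs II (5 mol%), CH2Cl2, 40 °C, Ar sparge to remove ethylene
Reagents that add atoms: none beyond reactant 11
Why: cross-metathesis of the 1,1-disubstituted alkene of 8 with the monosubstituted alkene of 11 (used in excess) gives the thermodynamically favoured E-trisubstituted alkene; the enone and the other trisubstituted alkene are inert.

**Step 10**
Reactants: 12
Product: 13 (4E,8E)-5,9-dimethyl-11-[(1R,2R)-1,2,6-trimethyl-4-oxocyclohex-5-en-1-yl]undeca-4,8-dienoic acid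
Conditions: LiOH·H2O, THF/MeOH/H2O, rt
Reagents that add atoms: lithium hydroxide, [Li+].[OH-]
Why: ester saponification; the β,β-disubstituted enone is untouched.

**Step 11**
Reactants: 13
Product: 14 N-hydroxyphthalimide (NHPI) ester
Conditions: NHPI, DIC, DMAP (cat.), CH2Cl2, rt
Reagents that add atoms: N-hydroxyphthalimide, O=C1c2ccccc2C(=O)N1O
Why: carbodiimide esterification gives a redox-active ester, so that radical formation is reductive and the electron-rich trisubstituted alkenes are not oxidized.

**Step 12**
Reactants: 14; 15 3-bromofuran-2(5H)-one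
Product: 16 cyclolinteinone
Conditions: NiCl2·glyme (10 mol%), dtbbpy (12 mol%), [Ir{dF(CF3)ppy}2(dtbbpy)]PF6 (1 mol%), Hantzsch ester (1.5 equiv), DMA, blue LEDs, 25 °C
Reagents that add atoms: none (15 supplies the butenolide)
Why: Proposed new method: Ir(II) formed by reductive quenching reduces the NHPI ester, which loses CO2 and phthalimide to give the primary radical •CH2CH2–CH=C(Me)–. Ni(0) adds oxidatively into the electron-poor vinylic C3–Br of 15, captures the radical, and reductive elimination forms the C(sp2)–C(sp3) bond, leaving both E-alkenes and the enone intact. The closest known reaction is Ni/photoredox decarboxylative alkenylation of redox-active esters with vinyl halides, but it has not been shown with a 3-halobutenolide, where competing Giese addition at C4 must be outcompeted.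

**Compound list**

| # | Name | SMILES | Role |
|---|---|---|---|
| 1 | (R)-3-methylcyclohexanone | C[C@@H]1CCCC(=O)C1 | starting material |
| 2 | (5R)-5-methyl-1-(trimethylsilyloxy)cyclohexene | C[C@H]1CC(O[Si](C)(C)C)=CCC1 | intermediate |
| 3 | (5R)-5-methylcyclohex-2-en-1-one | C[C@@H]1CC=CC(=O)C1 | intermediate |
| 4 | 4-bromo-2-methylbut-1-ene | C=C(C)CCBr | starting material |
| 5 | (5R,6S)-5-methyl-6-(3-methylbut-3-en-1-yl)cyclohex-2-en-1-one | C[C@@H]1CC=CC(=O)[C@H]1CCC(C)=C | intermediate |
| 6 | (5R,6R)-5,6-dimethyl-6-(3-methylbut-3-en-1-yl)cyclohex-2-en-1-one | C[C@@H]1CC=CC(=O)[C@]1(C)CCC(C)=C | intermediate |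
| 7 | (5R,6R)-1,5,6-trimethyl-6-(3-methylbut-3-en-1-yl)cyclohex-2-en-1-ol (C1 epimers) | C[C@@H]1CC=CC(C)(O)[C@]1(C)CCC(C)=C | intermediate |
| 8 | (4R,5R)-3,4,5-trimethyl-4-(3-methylbut-3-en-1-yl)cyclohex-2-en-1-one | CC1=CC(=O)C[C@@H](C)[C@@]1(C)CCC(C)=C | intermediate |
| 9 | hex-5-en-2-one | CC(=O)CCC=C | starting material |
| 10 | 3-methylhepta-1,6-dien-3-ol | C=CC(C)(O)CCC=C | intermediate |
| 11 | ethyl (4E)-5-methylnona-4,8-dienoate | CCOC(=O)CC/C=C(\C)CCC=C | intermediate |
| 12 | ethyl (4E,8E)-5,9-dimethyl-11-[(1R,2R)-1,2,6-trimethyl-4-oxocyclohex-5-en-1-yl]undeca-4,8-dienoate | CC1=CC(=O)C[C@@H](C)[C@@]1(C)CC/C(C)=C/CC/C(C)=C/CCC(=O)OCC | intermediate |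
| 13 | corresponding carboxylic acid | CC1=CC(=O)C[C@@H](C)[C@@]1(C)CC/C(C)=C/CC/C(C)=C/CCC(=O)O | intermediate |
| 14 | NHPI ester of 13 | CC1=CC(=O)C[C@@H](C)[C@@]1(C)CC/C(C)=C/CC/C(C)=C/CCC(=O)ON1C(=O)c2ccccc2C1=O | intermediate |
| 15 | 3-bromofuran-2(5H)-one | O=C1OCC=C1Br | starting material |
| 16 | cyclolinteinone | CC1=CC(=O)C[C@@H](C)[C@@]1(C)CC/C(C)=C/CC/C(C)=C/CCC1=CC(=O)OC1 | target |

**Total steps:** 12. **Longest linear sequence:** 10 (1 → 2 → 3 → 5 → 6 → 7 → 8 → 12 → 13 → 14 → 16).

**Three steps most likely to fail**
1. **Step 12 (proposed new coupling).** The primary radical may add to C4 of the butenolide, or the bromobutenolide may be hydrodebrominated. Fallback using known chemistry: Barton decarboxylative iodination of 13, then zinc insertion and Pd-catalyzed Negishi coupling of the alkylzinc with 3-bromofuran-2(5H)-one.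
2. **Step 9 (cross-metathesis).** The 1,1-disubstituted alkene is a poor partner and E/Z control may be modest. Fallback that changes the approach: in step 3 alkylate with 2-(2-bromoethyl)-2-methyl-1,3-dioxolane instead of 4, carry it through steps 4–6, and unmask the side-chain methyl ketone. Then build both E-alkenes by two rounds of vinylMgBr addition, Johnson–Claisen and Weinreb-amide/MeMgBr conversion to the methyl ketone, ending at the acid 13.
3. **Step 4 (quaternary methylation).** The diastereoselectivity at C6 could be low. Fallback that changes the approach: set C4 and C5 together by Ireland–Claisen rearrangement of the (S)-pent-3-en-2-ol ester of the 2-methylalkanoic acid bearing the chain, then MeLi to the methyl ketone, Wacker oxidation and aldol condensation to form the enone ring.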